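**Plan**
Ring A hides a keto-aldehyde. C6 (OH) with its neighbours C5 (OMe) and C7 (allyl) is a ketone flanked by its two α-carbons. C4–H, bonded to the furan carbon C3a, is a formyl carbon that has lost its oxygen.
The retrosynthesis cuts C4=C5 first (aldol condensation), then C7–allyl (enolate alkylation), then C6–C7 (lateral acylation of a 2-methylfuran).
The last cuts are one furan C–O bond (Paal–Knorr) and C3–C3a (alkylation of acetoacetate).
Forward, the fully substituted furan ring is made first from 3,4,5-trimethoxypropiophenone and ethyl acetoacetate. The C7–C6–C5 chain is then grown from the furan 2-methyl group and allylated.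
The ester and ketone are then brought to the aldehyde and ketone level, and ring A closes last.
The target has no stereocentre, and no step needs stereocontrol.

Key step: step 8

Remark: every sp3 stereocentre met along the way is racemic or a diastereomer mixture and is erased on aromatisation, so the SMILES of those compounds carry no configuration.

**Step 1**
Reactants: 1 3,4,5-trimethoxypropiophenone
Product: 2 2-bromo-1-(3,4,5-trimethoxyphenyl)propan-1-one (racemic)
Conditions: CuBr2 (2.1 equiv), EtOAc/CHCl3, reflux
Reagents that add atoms: CuBr2, [Cu+2].[Br-].[Br-]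
Why: Heterogeneous CuBr2 α-bromination of an enolisable aryl ketone should brominate only the enol carbon and spare the acyl-deactivated trimethoxyarene; the new centre is racemic and disappears in step 3.

**Step 2**
Reactants: 2 2-bromo-1-(3,4,5-trimethoxyphenyl)propan-1-one; 3 ethyl acetoacetate
Product: 4 ethyl 2-acetyl-3-methyl-4-oxo-4-(3,4,5-trimethoxyphenyl)butanoate (diastereomer mixture)
Conditions: NaH (1.1 equiv), 3 (1.2 equiv), THF, 0 °C; then 2, 0 °C to rt
Reagents that add atoms: none
Why: SN2 C-alkylation of a soft β-keto ester enolate by an α-bromo ketone is the standard entry to 2-acyl-1,4-diketones; it forms the future C3–C3a bond and places the aryl ketone where it will sit next to the ring oxygen, unlike the Feist–Benary aldol path.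

**Step 3**
Reactants: 4 ethyl 2-acetyl-3-methyl-4-oxo-4-(3,4,5-trimethoxyphenyl)butanoate
Product: 5 ethyl 2,4-dimethyl-5-(3,4,5-trimethoxyphenyl)furan-3-carboxylate
Conditions: p-TsOH·H2O (10 mol %), toluene, reflux, Dean–Stark
Reagents that add atoms: none
Why: Paal–Knorr furan synthesis; the acetyl and aroyl carbonyl groups stand 1,4 to each other and cyclodehydrate to the tetrasubstituted furan, while the ester and aryl ethers tolerate catalytic acid and both stereocentres vanish.

**Step 4**
Reactants: 5 ethyl 2,4-dimethyl-5-(3,4,5-trimethoxyphenyl)furan-3-carboxylate; 6 N,2-dimethoxy-N-methylacetamide (Weinreb amide of methoxyacetic acid)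
Product: 7 ethyl 2-(3-methoxy-2-oxopropyl)-4-methyl-5-(3,4,5-trimethoxyphenyl)furan-3-carboxylate
Conditions: LiN(iPr)2 (1.15 equiv), THF, −78 °C; then 6 (1.3 equiv), −78 to −40 °C; AcOH quench
Reagents that add atoms: none
Why: Lateral (vinylogous) deprotonation followed by Weinreb ketone synthesis, the furan counterpart of o-toluate lateral lithiation; only the 2-methyl group is conjugated to the ester through the C2=C3 bond, the ester is shielded by two flanking substituents against self-condensation, and the chelated adduct releases the ketone only on quench.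

**Step 5**
Reactants: 7 ethyl 2-(3-methoxy-2-oxopropyl)-4-methyl-5-(3,4,5-trimethoxyphenyl)furan-3-carboxylate; 8 allyl bromide
Product: 9 ethyl 2-(1-methoxy-2-oxohex-5-en-3-yl)-4-methyl-5-(3,4,5-trimethoxyphenyl)furan-3-carboxylate (racemic)
Conditions: K2CO3 (1.5 equiv), 8 (1.05 equiv), acetone, rt to 40 °C
Reagents that add atoms: none
Why: Enolate C-alkylation of a doubly activated methylene; the CH2 between the ketone and the ester-bearing furan should be about as acidic as a β-keto ester, far more so than the CH2OMe side, so the soft allyl halide should enter at the future C7, and any O-allyl enol ether would converge on the same product by Claisen rearrangement.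

**Step 6**
Reactants: 9 ethyl 2-(1-methoxy-2-oxohex-5-en-3-yl)-4-methyl-5-(3,4,5-trimethoxyphenyl)furan-3-carboxylate
Product: 10 3-[3-(hydroxymethyl)-4-methyl-5-(3,4,5-trimethoxyphenyl)furan-2-yl]-1-methoxyhex-5-en-2-ol (diastereomer mixture)
Conditions: iBu2AlH (4.5 equiv), CH2Cl2, −78 to 0 °C; aq. potassium sodium tartrate
Reagents that add atoms: none
Why: Exhaustive hydride reduction of the ketone and ester; the weakly basic, Lewis acidic hydride should reduce the ketone faster than it enolises it, the terminal alkene, furan and aryl ethers are inert below 0 °C, and the carbinol configuration does not matter because it is oxidised away in step 7.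

**Step 7**
Reactants: 10 3-[3-(hydroxymethyl)-4-methyl-5-(3,4,5-trimethoxyphenyl)furan-2-yl]-1-methoxyhex-5-en-2-ol
Product: 11 2-(1-methoxy-2-oxohex-5-en-3-yl)-4-methyl-5-(3,4,5-trimethoxyphenyl)furan-3-carbaldehyde (racemic)
Conditions: (COCl)2 (3 equiv), DMSO (6 equiv), CH2Cl2, −78 °C; then Et3N (10 equiv), −78 to −20 °C; cold pH 7 buffer
Reagents that add atoms: none
Why: Double Swern oxidation; both hydroxyl groups of this 1,5-diol are activated at −78 °C before base releases either carbonyl group, which should prevent lactol formation and over-oxidation to a lactone, and any premature ring closure by the amine only moves material toward the target.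

**Step 8**
Reactants: 11 2-(1-methoxy-2-oxohex-5-en-3-yl)-4-methyl-5-(3,4,5-trimethoxyphenyl)furan-3-carbaldehyde
Product: 14 7-allyl-5-methoxy-3-methyl-2-(3,4,5-trimethoxyphenyl)benzofuran-6-ol, via aldol adduct 12 (not isolated), via cyclohexadienone 13 (not isolated)
Conditions: K2CO3 (2 equiv), degassed MeOH (0.02 M), Ar, rt; then 1 M HCl
Reagents that add atoms: none
Why: The base enolises the ketone reversibly on both sides; the OMe-bearing enolate carbon C5 adds to the formyl carbon C4 on the neighbouring furan position to give 12, E1cB loss of water installs C4=C5 in 13, and removal of the remaining C7–H turns 13 into the phenolate of 14. The closest known reaction type is the intramolecular aldol condensation–aromatisation by which 2-(2-oxoalkyl)aryl aldehydes give 2-naphthols, run here on a furan so that a benzofuran-6-ol results. Ring A closes in the favoured 6-(enolendo)-exo-trig mode. The C4 and C5 centres of 12 and the C7 centre carried from 11 are all erased, so no stereocontrol is required. The selectivity needed is the choice between the two enolates: the more stable C7 enolate could only reach the aldehyde through a four-membered ring and simply reverts to 11, whereas the C5 enolate closes a six-membered ring, so the connectivity of the chain dictates the 5-OMe/6-OH/7-allyl order. The aromatic stabilisation gained in the final proton shift pulls all preceding equilibria forward, while dilution and exclusion of air guard against intermolecular aldol reaction and phenolate oxidation.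

**Compound list**
1 | 1-(3,4,5-trimethoxyphenyl)propan-1-one (3,4,5-trimethoxypropiophenone) | CCC(=O)c1cc(OC)c(OC)c(OC)c1 | starting material
2 | 2-bromo-1-(3,4,5-trimethoxyphenyl)propan-1-one (racemic) | CC(Br)C(=O)c1cc(OC)c(OC)c(OC)c1 | intermediate
3 | ethyl acetoacetate | CCOC(=O)CC(C)=O | starting material
4 | ethyl 2-acetyl-3-methyl-4-oxo-4-(3,4,5-trimethoxyphenyl)butanoate (diastereomer mixture) | CCOC(=O)C(C(C)=O)C(C)C(=O)c1cc(OC)c(OC)c(OC)c1 | intermediate
5 | ethyl 2,4-dimethyl-5-(3,4,5-trimethoxyphenyl)furan-3-carboxylate | CCOC(=O)c1c(C)oc(-c2cc(OC)c(OC)c(OC)c2)c1C | intermediate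
6 | N,2-dimethoxy-N-methylacetamide | COCC(=O)N(C)OC | starting material
7 | ethyl 2-(3-methoxy-2-oxopropyl)-4-methyl-5-(3,4,5-trimethoxyphenyl)furan-3-carboxylate | CCOC(=O)c1c(CC(=O)COC)oc(-c2cc(OC)c(OC)c(OC)c2)c1C | intermediate
8 | allyl bromide | C=CCBr | starting material
9 | ethyl 2-(1-methoxy-2-oxohex-5-en-3-yl)-4-methyl-5-(3,4,5-trimethoxyphenyl)furan-3-carboxylate (racemic) | CCOC(=O)c1c(C(CC=C)C(=O)COC)oc(-c2cc(OC)c(OC)c(OC)c2)c1C | intermediate
10 | 3-[3-(hydroxymethyl)-4-methyl-5-(3,4,5-trimethoxyphenyl)furan-2-yl]-1-methoxyhex-5-en-2-ol (diastereomer mixture) | C=CCC(C(O)COC)c1oc(-c2cc(OC)c(OC)c(OC)c2)c(C)c1CO | intermediate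
11 | 2-(1-methoxy-2-oxohex-5-en-3-yl)-4-methyl-5-(3,4,5-trimethoxyphenyl)furan-3-carbaldehyde (racemic) | C=CCC(C(=O)COC)c1oc(-c2cc(OC)c(OC)c(OC)c2)c(C)c1C=O | intermediate
12 | 7-allyl-4-hydroxy-5-methoxy-3-methyl-2-(3,4,5-trimethoxyphenyl)-4,5-dihydrobenzofuran-6(7H)-one (diastereomer mixture, not isolated) | C=CCC1C(=O)C(OC)C(O)c2c(C)c(-c3cc(OC)c(OC)c(OC)c3)oc21 | intermediate
13 | 7-allyl-5-methoxy-3-methyl-2-(3,4,5-trimethoxyphenyl)benzofuran-6(7H)-one (racemic, not isolated) | C=CCC1C(=O)C(OC)=Cc2c(C)c(-c3cc(OC)c(OC)c(OC)c3)oc21 | intermediate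
14 | 7-allyl-5-methoxy-3-methyl-2-(3,4,5-trimethoxyphenyl)benzofuran-6-ol | C=CCc1c(O)c(OC)cc2c(C)c(-c3cc(OC)c(OC)c(OC)c3)oc12 | target

Total step count: 8. Longest linear sequence: 8 steps (1 to 14).

**Steps most likely to fail**

**Step 4 (lateral acylation).**
- What may go wrong: deprotonation of the 2-methyl group may be incomplete. The lithiated ester may condense with ester that has not yet reacted. The anion may be quenched by proton transfer from the amide. The adduct alkoxide may close onto the neighbouring ester.
- Fallback: it sets out from 2 and comes back at 7. It brings the future C7 in with the dicarbonyl building block, so no strong-base metalation of a methyl group is needed.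
- Bromo ketone 2 alkylates the sodium enolate of diethyl 3-oxopentanedioate (NaH, THF) to give diethyl 2-[1-oxo-1-(3,4,5-trimethoxyphenyl)propan-2-yl]-3-oxopentanedioate F1.
- Paal–Knorr closure (p-TsOH, toluene, reflux) gives ethyl 2-(2-ethoxy-2-oxoethyl)-4-methyl-5-(3,4,5-trimethoxyphenyl)furan-3-carboxylate F2.
- The activated CH2 of F2 is deprotonated with LiN(SiMe3)2 (2.1 equiv, THF, −78 °C) and C-acylated with methoxyacetyl chloride. This gives ethyl 2-(1-ethoxy-4-methoxy-1,3-dioxobutan-2-yl)-4-methyl-5-(3,4,5-trimethoxyphenyl)furan-3-carboxylate F3.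
- Krapcho dealkoxycarbonylation (LiCl, wet DMSO, 140 °C) removes only the side-chain ester that is β to the ketone and returns 7.

**Step 5 (C-allylation).**
- What may go wrong: a second allylation at the same carbon, persistent O-allylation, or attack of the enolate oxygen on the adjacent ester could erode the yield of the mono-C-allyl ketone.
- Fallback: it sets out from 5 and comes back at 9. It reverses the order of the two C–C bond formations.
- Lateral deprotonation of 5 (LiN(iPr)2, THF, −78 °C) and alkylation with 8 gives ethyl 2-(but-3-en-1-yl)-4-methyl-5-(3,4,5-trimethoxyphenyl)furan-3-carboxylate F4. Its anion is less stabilised than that of 5, so over-alkylation is disfavoured.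
- A second lateral deprotonation of F4 and addition to Weinreb amide 6 delivers 9 directly. No free enolate of the ketone is ever exposed to an alkylating agent.

**Step 8 (aldol benzannulation).**
- What may go wrong: the doubly activated C7–H is removed first, and the branched, extended enolate may hold the material back. Slow deacylation of the side-chain ketone by methoxide (retro-Claisen cleavage) or oxidation of the electron-rich phenolate could then take over.
- Fallback: it sets out from 7 and comes back at 14. The ring is closed on the unbranched chain, the closest hetero-analogue of the parent 2-(2-oxopropyl)benzaldehyde case, and the allyl group is brought in afterwards.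
- iBu2AlH reduction of 7 gives 1-[3-(hydroxymethyl)-4-methyl-5-(3,4,5-trimethoxyphenyl)furan-2-yl]-3-methoxypropan-2-ol F5.
- Swern oxidation gives 2-(3-methoxy-2-oxopropyl)-4-methyl-5-(3,4,5-trimethoxyphenyl)furan-3-carbaldehyde F6.
- K2CO3 in MeOH closes ring A to 5-methoxy-3-methyl-2-(3,4,5-trimethoxyphenyl)benzofuran-6-ol F7.
- O-allylation with 8 (K2CO3, acetone) gives 6-(allyloxy)-5-methoxy-3-methyl-2-(3,4,5-trimethoxyphenyl)benzofuran F8.
- Aromatic Claisen rearrangement (N,N-diethylaniline, 200 °C) moves the allyl group to C7. This is the only free ortho position because C5 carries the methoxy group, and the product is 14.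

**Further compounds**
F1 | step 4 | diethyl 2-[1-oxo-1-(3,4,5-trimethoxyphenyl)propan-2-yl]-3-oxopentanedioate | CCOC(=O)CC(=O)C(C(=O)OCC)C(C)C(=O)c1cc(OC)c(OC)c(OC)c1
F2 | step 4 | ethyl 2-(2-ethoxy-2-oxoethyl)-4-methyl-5-(3,4,5-trimethoxyphenyl)furan-3-carboxylate | CCOC(=O)Cc1oc(-c2cc(OC)c(OC)c(OC)c2)c(C)c1C(=O)OCC
F3 | step 4 | ethyl 2-(1-ethoxy-4-methoxy-1,3-dioxobutan-2-yl)-4-methyl-5-(3,4,5-trimethoxyphenyl)furan-3-carboxylate | CCOC(=O)C(C(=O)COC)c1oc(-c2cc(OC)c(OC)c(OC)c2)c(C)c1C(=O)OCC
F4 | step 5 | ethyl 2-(but-3-en-1-yl)-4-methyl-5-(3,4,5-trimethoxyphenyl)furan-3-carboxylate | C=CCCc1oc(-c2cc(OC)c(OC)c(OC)c2)c(C)c1C(=O)OCC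
F5 | step 8 | 1-[3-(hydroxymethyl)-4-methyl-5-(3,4,5-trimethoxyphenyl)furan-2-yl]-3-methoxypropan-2-ol | COCC(O)Cc1oc(-c2cc(OC)c(OC)c(OC)c2)c(C)c1CO
F6 | step 8 | 2-(3-methoxy-2-oxopropyl)-4-methyl-5-(3,4,5-trimethoxyphenyl)furan-3-carbaldehyde | COCC(=O)Cc1oc(-c2cc(OC)c(OC)c(OC)c2)c(C)c1C=O
F7 | step 8 | 5-methoxy-3-methyl-2-(3,4,5-trimethoxyphenyl)benzofuran-6-ol | COc1cc2c(C)c(-c3cc(OC)c(OC)c(OC)c3)oc2cc1O
F8 | step 8 | 6-(allyloxy)-5-methoxy-3-methyl-2-(3,4,5-trimethoxyphenyl)benzofuran | C=CCOc1cc2oc(-c3cc(OC)c(OC)c(OC)c3)c(C)c2cc1OC
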